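(Readings and results are calculated with made-up constants, noise included.)

Late in the earlier runs the target readings stand still: east target reads 45 % at 1.25 d and 47 % at 20.0 d, a step of the size of the scatter, so I take 15 d for a point on the plateau and ask what that plateau is made of.

| flask | solid substrate | coupling partner | remark | time |
|---|---|---|---|---|
| east | 0.014 M | 0.0075 M (in portions, 3) | run made earlier; portions every 2.5 h |  |
| north-east | 0.014 M | 0.017 M (in portions, 3) | run made earlier; portions every 2.5 h |  |
| north | 0.021 M | 0.0112 M (in portions, 3) | run made earlier; portions every 2.5 h |  |
| flask | 0.014 M | 0.0112 M (in portions, 3) | the portions of coupling partner follow each other after 2.5 h, the first at the start | 15 d |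

| run | time / d | target / % | side product / % |
|---|---|---|---|
| east | 1.25 | 45 | 9 |
| east | 2.50 | 49 | 12 |
| east | 4.00 | 46 | 7 |
| east | 6.00 | 48 | 12 |
| east | 10.0 | 50 | 12 |
| east | 20.0 | 47 | 6 |
| north-east | 1.25 | 83 | 11 |
| north-east | 2.50 | 78 | 14 |
| north-east | 4.00 | 78 | 11 |
| north-east | 6.00 | 77 | 12 |
| north-east | 10.0 | 77 | 9 |
| north-east | 20.0 | 80 | 12 |
| north | 1.25 | 42 | 19 |
| north | 2.50 | 41 | 19 |
| north | 5.00 | 48 | 17 |
| north | 10.0 | 45 | 19 |
| north | 20.0 | 48 | 17 |

(readings scatter by 2 percentage points)

- percentages count the solid substrate that a species holds: one side product or homo dimer counts as two
- solid, in amounts per volume of the solution: solid substrate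
- the earlier runs were read with a standard deviation of 2 percentage points
- candidate steps: solid substrate <-> dissolved substrate; dissolved substrate + coupling partner -> target; solid substrate + target -> side product; 2 solid substrate -> homo dimer
- at the start none of the solid substrate is in solution
- what has only dissolved of solid substrate counts as not reacted

1. amount of target at 15 d, in percent of the solid substrate charged
2. amount of side product at 15 d, in percent of the solid substrate charged

I follow the flask in slow motion. At the very start no substrate is in solution and no target stands, so the side-product step waits for target. Solid substrate dissolves, and dissolved substrate takes up coupling partner as each portion arrives. In the middle, target stands beside solid substrate, so side product forms, and each side product holds one coupling partner unit but two substrate units. Towards the end, the last portion goes in at 5.00 h, earlier than the first reading of the earlier runs.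

So I count the take-up, target plus half the side product, and hold it against the charge ratio c(coupling partner)/c(solid substrate). With coupling partner in excess (ratio 121 %), the north-east readings from 6.00 d on give the take-up ceiling, the take-up read at this solid charge with coupling partner in excess, 83.5 %. East, at ratio 53.6 %, stays below it, with a take-up of 53.3 %.

This flask has ratio 80.0 %, below the ceiling, so I expect coupling partner to be the limiting reagent here. Taking side product at the north-east reading, 11.0 %, since the solid charge is the same, I reckon target at 74.5 %.

The forecast gives 72 % target and 11 % side product, holding that “Each side product carries one coupling-partner unit”. Its target lies 2.5 percentage points below mine, a gap it assigns to extra dimer loss between smaller portions.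

The flask gives 74.4 % target and 11.3 % side product, both forecast numbers within their margins.

    solid substrate ⇌ dissolved substrate, rate k1*(cs1 - [dissolved substrate]) while solid is left; crystals form when [dissolved substrate] > cs1 (solubility = 5.60 mM, k = 0.220 /h)
    dissolved substrate + coupling partner → target (k = 1200 /M/h)
    solid substrate + target → side product (k = 3.60 /M/h)
    2 solid substrate → homo dimer (k = 1.20 /M/h)

The take-up of this flask is 80.1 %, level with its ratio and below the ceiling, with 0 % of its coupling partner left. A neighbouring flask charged with 0.019 M of coupling partner has ratio 136 %, above the ceiling. Its take-up is 84.1 %, level with the ceiling; it holds 78.4 % target, and of its own charge of coupling partner 38 % is left.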